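**Strategy.** Units are numbered 1–4 from the chain top (1 C4→2 C6, 2 C4→3 C8, 3 C4→4 C6; ring A phloroglucinol, ring B catechol, ring C pyran). The route rests on cutting the C4–C4a bond of ring C in unit 3, whose C4 is 3,4-trans and also bonded to C6 of unit 4. One Friedel–Crafts opening of a trans-oxirane by a symmetric 3,5-dibenzyloxyphenyl ether closes that ring, sets C4 by inversion and frees O3. The precursor is the open-chain aryl ether of an epoxy carbinol carrying ring B and, on the oxirane, C6 of 8-bromo unit 4. The all-cis units 1 and 2 arrive later as a catechin-derived dimer, corrected at C3 by oxidation–reduction.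

Key step: step 10

Remarks on the chemistry:
- 3,4-Dibenzyloxyacetophenone, 3,5-dibenzyloxyphenol, (+)-catechin and (−)-catechin are taken as purchased.
- The 4-(2-ethoxyethoxy) ethers are drawn as the C4 epimer expected from the oxidation; that centre is erased when the ether ionises.
- The aryl oxiranes made in steps 8 and 9 are acid-labile, so they are passed only through triethylamine-deactivated silica and used without storage; for the same reason the oxirane is installed while the neighbouring carbon is still a ketone.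

Step 1
Reactants: 1 (−)-epicatechin
Product: 2 5,7,3',4'-tetra-O-benzyl-(−)-epicatechin
Conditions: BnBr (4.4 equiv), K2CO3, DMF, 0 °C to rt
Reagents that add atoms: benzyl bromide, BrCc1ccccc1
Why: Williamson etherification in which only the four phenols are deprotonated by the carbonate, so the secondary 3-OH stays free and C2/C3 are untouched.

Step 2
Reactants: 2 5,7,3',4'-tetra-O-benzyl-(−)-epicatechin
Product: 3 3,5,7,3',4'-penta-O-benzyl-(−)-epicatechin
Conditions: NaH, BnBr, n-Bu4NI (cat.), THF/DMF, 0 °C to rt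
Reagents that add atoms: benzyl bromide, BrCc1ccccc1
Why: Williamson etherification of the secondary alkoxide, which protects O3 of unit 4 against the later Grignard, Mitsunobu and oxidation steps.

Step 3
Reactants: 3 3,5,7,3',4'-penta-O-benzyl-(−)-epicatechin
Product: 4 8-bromo-3,5,7,3',4'-penta-O-benzyl-(−)-epicatechin
Conditions: NBS (1.0 equiv), CH2Cl2, −78 °C to rt
Reagents that add atoms: N-bromosuccinimide, O=C1CCC(=O)N1Br
Why: electrophilic aromatic bromination, which in perbenzylated flavan-3-ols goes first to C8 of ring A and thereby blocks that carbon for every later coupling.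

Step 4
Reactants: 4 8-bromo-3,5,7,3',4'-penta-O-benzyl-(−)-epicatechin
Product: 5 8-bromo-6-iodo-3,5,7,3',4'-penta-O-benzyl-(−)-epicatechin
Conditions: NIS (1.2 equiv), CF3CO2H (0.1 equiv), CH2Cl2/MeCN, 0 °C to rt, dark
Reagents that add atoms: N-iodosuccinimide, O=C1CCC(=O)N1I
Why: electrophilic aromatic iodination at C6, the only remaining ring A carbon, which lies between two benzyloxy groups and is more electron-rich than any ring B position.

Step 5
Reactants: 5 8-bromo-6-iodo-3,5,7,3',4'-penta-O-benzyl-(−)-epicatechin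
Product: 7 8-bromo-6-formyl-3,5,7,3',4'-penta-O-benzyl-(−)-epicatechin, via arylmagnesium chloride 6 (not isolated)
Conditions: i-PrMgCl·LiCl (1.1 equiv), THF, −20 °C; DMF (3 equiv), −20 °C to rt; aq NH4Cl
Reagents that add atoms: N,N-dimethylformamide, CN(C)C=O; isopropylmagnesium chloride, CC(C)[Mg]Cl (MgCl of intermediate 6 only)
Why: iodine–magnesium exchange, much faster at the C–I bond flanked by two alkoxy groups than at C–Br, followed by Bouveault formylation of the aryl Grignard puts the aldehyde on C6.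

Step 6
Reactants: 7 8-bromo-6-formyl-3,5,7,3',4'-penta-O-benzyl-(−)-epicatechin; 8 3,4-dibenzyloxyacetophenone
Product: 9 (E)-1-[3,4-bis(benzyloxy)phenyl]-3-(8-bromo-penta-O-benzylepicatechin-6-yl)prop-2-en-1-one
Conditions: KOH (aq), EtOH/THF, rt
Reagents that add atoms: none
Why: Claisen–Schmidt condensation of the acetophenone enolate with the non-enolisable aldehyde, whose aldol dehydrates by E1cB to the conjugated (E)-enone as known for 2,4,6-trialkoxybenzaldehydes.

Step 7
Reactants: 9 (E)-enone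
Product: 10 [3,4-bis(benzyloxy)phenyl][(2R,3S)-3-(8-bromo-penta-O-benzylepicatechin-6-yl)oxiran-2-yl]methanone (trans-epoxy ketone)
Conditions: poly-L-leucine, urea·H2O2, DBU, THF, rt
Reagents that add atoms: hydrogen peroxide (used as its urea adduct), OO
Why: Juliá–Colonna epoxidation (Weitz–Scheffer hydroperoxide addition inside the helical peptide), which for chalcone-type enones with poly-L-leucine should give the (2R,3S)-trans-epoxy ketone, so the catalyst sets C3 and the pre-inversion C4 of unit 3 while the carbonyl still keeps the aryl oxirane from ionising.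

Step 8
Reactants: 10 trans-epoxy ketone
Product: 11 (S)-[3,4-bis(benzyloxy)phenyl][(2S,3S)-3-(8-bromo-penta-O-benzylepicatechin-6-yl)oxiran-2-yl]methanol (erythro epoxy alcohol)
Conditions: NaBH4, CaCl2, MeOH/THF, −20 °C; basic work-up
Reagents that add atoms: none
Why: chelation-controlled borohydride reduction of an α,β-epoxy ketone, in which hydride adds to the calcium-bridged syn carbonyl/oxirane from the face away from the ring carbon and should give the erythro (anti) carbinol.

Step 9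
Reactants: 11 erythro epoxy alcohol; 12 3,5-dibenzyloxyphenol
Product: 13 (2R,3S)-2-{(R)-[3,4-bis(benzyloxy)phenyl][3,5-bis(benzyloxy)phenoxy]methyl}-3-(8-bromo-penta-O-benzylepicatechin-6-yl)oxirane (threo ether; trans-oxirane)
Conditions: PPh3, DIAD, toluene, 0 °C to rt; filtration through Et3N-treated silica
Reagents that add atoms: none
Why: Mitsunobu etherification, in which SN2 displacement of the oxyphosphonium by the phenoxide inverts the carbinol carbon (erythro to threo) and so sets the future C2 of unit 3 as 2R, the adjacent oxirane oxygen and the non-polar solvent disfavouring ionisation.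

Step 10
Reactants: 13 threo epoxy aryl ether
Product: 14 5,7,3',4'-tetra-O-benzylepicatechin-(4β→6)-8-bromo-3,5,7,3',4'-penta-O-benzylepicatechin (free 3-OH in the upper unit; 3,4-trans)
Conditions: BF3·OEt2 (0.3 equiv), CH2Cl2, −78 °C; Et3N quench
Reagents that add atoms: none
Why: BF3 binds the oxirane oxygen, the benzylic C4–O bond (weakened by the trioxygenated ring A of unit 4) stretches, and an ortho carbon of the 3,5-dibenzyloxyphenyl ether attacks C4 from the side opposite the departing oxygen, after which proton loss restores the arene and leaves O3 as the free hydroxyl. The closest known reaction type is the Lewis-acid or fluoroalcohol promoted epoxide–arene cyclisation of 3-aryl glycidyl aryl ethers to trans-4-arylchroman-3-ols. Ring C of unit 3 closes in the 6-endo mode, both oxirane carbons ending up in the pyran ring, whereas the 5-exo alternative would need attack at the non-benzylic C3. The one new stereocentre, C4, is fixed by inversion at the oxirane carbon, which places unit 4 trans to O3, while C2 and C3 pass through unchanged. The step needs regioselectivity for C4 over C3 and for the aryl ether over ring B; the first is secured by the cation-stabilising ring A of unit 4, the second by the two equivalent, triply activated ortho carbons of the symmetric ether against a less nucleophilic ring B that could only close a five-membered ring. Low temperature and substoichiometric acid are chosen to suppress hydride shift to the C3 ketone.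

Step 11
Reactants: 14 unit 3–unit 4 dimer bearing the free 3-OH
Product: 15 3,5,7,3',4'-penta-O-benzylepicatechin-(4β→6)-8-bromo-3,5,7,3',4'-penta-O-benzylepicatechin
Conditions: NaH, BnBr, n-Bu4NI (cat.), DMF, 0 °C to rt
Reagents that add atoms: benzyl bromide, BrCc1ccccc1
Why: Williamson etherification that caps O3 of unit 3, so that later only the 3-OH groups of units 1 and 2 are oxidised.

Step 12
Reactants: 16 (+)-catechin
Product: 17 5,7,3',4'-tetra-O-benzyl-(+)-catechin
Conditions: BnBr (4.4 equiv), K2CO3, DMF, 0 °C to rt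
Reagents that add atoms: benzyl bromide, BrCc1ccccc1
Why: Williamson etherification of the four phenols only, as in step 1.

Step 13
Reactants: 17 5,7,3',4'-tetra-O-benzyl-(+)-catechin
Product: 18 (2R,3S,4S)-5,7,3',4'-tetra-O-benzyl-4-(2-ethoxyethoxy)flavan-3-ol
Conditions: DDQ (2 equiv), 2-ethoxyethanol (5 equiv), CH2Cl2, rt
Reagents that add atoms: 2-ethoxyethanol, CCOCCO
Why: benzylic oxidation by DDQ hydride abstraction at C4, assisted by the ring A oxygens, with capture of the cation by the alcohol, the standard C4 activation of benzylated flavan-3-ols.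

Step 14
Reactants: 18 (2R,3S,4S)-5,7,3',4'-tetra-O-benzyl-4-(2-ethoxyethoxy)flavan-3-ol
Product: 19 (2R,3S,4S)-6,8-dibromo-5,7,3',4'-tetra-O-benzyl-4-(2-ethoxyethoxy)flavan-3-ol
Conditions: NBS (2.2 equiv), CH2Cl2, −40 °C to rt
Reagents that add atoms: N-bromosuccinimide, O=C1CCC(=O)N1Br
Why: twofold electrophilic aromatic bromination (C8, then C6) caps both nucleophilic ring A carbons so that this donor cannot condense with itself, the neutral conditions sparing the acid-labile C4 benzylic ether.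

Step 15
Reactants: 20 (−)-catechin
Product: 21 5,7,3',4'-tetra-O-benzyl-(−)-catechin
Conditions: BnBr (4.4 equiv), K2CO3, DMF, 0 °C to rt
Reagents that add atoms: benzyl bromide, BrCc1ccccc1
Why: Williamson etherification of the four phenols only, as in step 1.

Step 16
Reactants: 21 5,7,3',4'-tetra-O-benzyl-(−)-catechin
Product: 22 8-bromo-5,7,3',4'-tetra-O-benzyl-(−)-catechin
Conditions: NBS (1.0 equiv), CH2Cl2, −78 °C to rt
Reagents that add atoms: N-bromosuccinimide, O=C1CCC(=O)N1Br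
Why: electrophilic aromatic bromination at C8, as in step 3, which leaves C6 as the only nucleophilic ring A carbon of unit 2.

Step 17
Reactants: 19 (2R,3S,4S)-6,8-dibromo-5,7,3',4'-tetra-O-benzyl-4-(2-ethoxyethoxy)flavan-3-ol; 22 8-bromo-5,7,3',4'-tetra-O-benzyl-(−)-catechin
Product: 23 6,8-dibromo-5,7,3',4'-tetra-O-benzyl-(+)-catechin-(4α→6)-8-bromo-5,7,3',4'-tetra-O-benzyl-(−)-catechin (3,4-trans; both 3-OH free)
Conditions: Me3SiOTf (0.5 equiv), nucleophile in 2.5-fold excess, 4 Å MS, CH2Cl2, −78 to −40 °C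
Reagents that add atoms: none
Why: Lewis-acid promoted interflavan Friedel–Crafts coupling, in which the C4 cation released from the 4-alkoxy donor is attacked by C6 of the 8-bromo nucleophile (C8 being brominated) anti to the neighbouring 3-OH, giving the 3,4-trans 4→6 bond as is usual for catechin-type donors.

Step 18
Reactants: 23 unit 1–unit 2 dimer
Product: 24 4-(2-ethoxyethoxy) derivative of the tribromo catechin dimer (ether at C4 of the lower unit; 3,4-cis)
Conditions: DDQ (2 equiv), 2-ethoxyethanol (5 equiv), CH2Cl2, rt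
Reagents that add atoms: 2-ethoxyethanol, CCOCCO
Why: DDQ benzylic oxidation at the only methylene, C4 of unit 2, the way benzylated procyanidin dimers are turned into chain-extension donors, the methine C4–H of unit 1 being shielded by two flanking benzyloxy groups and a dibrominated ring.

Step 19
Reactants: 24 dimeric 4-(2-ethoxyethoxy) donor; 15 3,5,7,3',4'-penta-O-benzylepicatechin-(4β→6)-8-bromo-3,5,7,3',4'-penta-O-benzylepicatechin
Product: 25 benzylated tetrabromo tetramer in which the two upper units are catechin-type (2,3-trans-3,4-trans; 3-OH free)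
Conditions: Me3SiOTf (0.5 equiv), nucleophile in 1.3-fold excess, 4 Å MS, CH2Cl2, −78 to −40 °C
Reagents that add atoms: none
Why: interflavan Friedel–Crafts coupling in which the fully bromine-capped donor can only meet the nucleophile at C8 of unit 3, the usual and less hindered site of chain extension (unit 4 is blocked at C6 and C8), and attack anti to the 3-OH gives the 3,4-trans bond between C4 of unit 2 and C8 of unit 3.

Step 20
Reactants: 25 benzylated tetramer (3-OH free in units 1 and 2)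
Product: 26 benzylated tetrabromo tetramer bis(flavan-3-one) (C3 ketones in the two upper units)
Conditions: Dess–Martin periodinane (3 equiv), NaHCO3, wet CH2Cl2, 0 °C to rt
Reagents that add atoms: none
Why: Dess–Martin oxidation of the only two free secondary alcohols under buffered conditions, as used for the catechin-to-epicatechin interconversion, with the 2,4-cis-diaryl ketone being the more stable C4 epimer should any enolisation occur.

Step 21
Reactants: 26 diketone
Product: 27 benzylated tetrabromo tetramer of target configuration (two upper units 2,3-cis-3,4-cis; 3-OH free)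
Conditions: LiBH(s-Bu)3 (L-Selectride, 3 equiv), LiBr, THF, −78 °C; aq work-up
Reagents that add atoms: none
Why: substrate-controlled reduction with a bulky hydride, as in the flavan-3-one to epicatechin reduction, where the C2 and C4 aryl groups lie on one face of each ketone so that hydride adds from the other and the new 3-OH is cis to both.

Step 22
Reactants: 27 protected tetramer
Product: 28 CNP0120618.3
Conditions: H2 (1 atm), Pd(OH)2/C, Et3N, THF/MeOH/H2O, rt
Reagents that add atoms: none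
Why: catalytic hydrogenolysis of the eighteen benzyl ethers together with hydrodebromination of the four aryl bromides, the amine buffering HBr so that the acid-labile interflavan bonds survive.

**Compound list**

1 | (−)-epicatechin | Oc1cc(O)c2c(c1)O[C@H](c1ccc(O)c(O)c1)[C@H](O)C2 | starting material
2 | 5,7,3',4'-tetra-O-benzyl-(−)-epicatechin | c9ccccc9COc1cc(OCc9ccccc9)c2c(c1)O[C@H](c1ccc(OCc9ccccc9)c(OCc9ccccc9)c1)[C@H](O)C2 | intermediate
3 | 3,5,7,3',4'-penta-O-benzyl-(−)-epicatechin | c9ccccc9COc1cc(OCc9ccccc9)c2c(c1)O[C@H](c1ccc(OCc9ccccc9)c(OCc9ccccc9)c1)[C@H](OCc9ccccc9)C2 | intermediate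
4 | 8-bromo-3,5,7,3',4'-penta-O-benzyl-(−)-epicatechin | c1c(OCc9ccccc9)c(Br)c3c(c1OCc9ccccc9)C[C@@H](OCc9ccccc9)[C@@H](c1ccc(OCc9ccccc9)c(OCc9ccccc9)c1)O3 | intermediate
5 | 8-bromo-6-iodo-3,5,7,3',4'-penta-O-benzyl-(−)-epicatechin | Ic1c(OCc9ccccc9)c(Br)c3c(c1OCc9ccccc9)C[C@@H](OCc9ccccc9)[C@@H](c1ccc(OCc9ccccc9)c(OCc9ccccc9)c1)O3 | intermediate
6 | C6 arylmagnesium chloride of 5 (8-bromo retained) | Cl[Mg]c1c(OCc9ccccc9)c(Br)c3c(c1OCc9ccccc9)C[C@@H](OCc9ccccc9)[C@@H](c1ccc(OCc9ccccc9)c(OCc9ccccc9)c1)O3 | intermediate (not isolated)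
7 | 8-bromo-6-formyl-3,5,7,3',4'-penta-O-benzyl-(−)-epicatechin | O=Cc1c(OCc9ccccc9)c(Br)c3c(c1OCc9ccccc9)C[C@@H](OCc9ccccc9)[C@@H](c1ccc(OCc9ccccc9)c(OCc9ccccc9)c1)O3 | intermediate
8 | 3,4-dibenzyloxyacetophenone | CC(=O)c1ccc(OCc9ccccc9)c(OCc9ccccc9)c1 | starting material
9 | (E)-1-[3,4-bis(benzyloxy)phenyl]-3-(8-bromo-penta-O-benzylepicatechin-6-yl)prop-2-en-1-one | O=C(c1ccc(OCc9ccccc9)c(OCc9ccccc9)c1)/C=C/c1c(OCc9ccccc9)c(Br)c3c(c1OCc9ccccc9)C[C@@H](OCc9ccccc9)[C@@H](c1ccc(OCc9ccccc9)c(OCc9ccccc9)c1)O3 | intermediate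
10 | [3,4-bis(benzyloxy)phenyl][(2R,3S)-3-(8-bromo-penta-O-benzylepicatechin-6-yl)oxiran-2-yl]methanone | O=C(c1ccc(OCc9ccccc9)c(OCc9ccccc9)c1)[C@@H]2O[C@H]2c1c(OCc9ccccc9)c(Br)c3c(c1OCc9ccccc9)C[C@@H](OCc9ccccc9)[C@@H](c1ccc(OCc9ccccc9)c(OCc9ccccc9)c1)O3 | intermediate
11 | (S)-[3,4-bis(benzyloxy)phenyl][(2S,3S)-3-(8-bromo-penta-O-benzylepicatechin-6-yl)oxiran-2-yl]methanol (erythro) | O[C@@H](c1ccc(OCc9ccccc9)c(OCc9ccccc9)c1)[C@@H]2O[C@H]2c1c(OCc9ccccc9)c(Br)c3c(c1OCc9ccccc9)C[C@@H](OCc9ccccc9)[C@@H](c1ccc(OCc9ccccc9)c(OCc9ccccc9)c1)O3 | intermediate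
12 | 3,5-dibenzyloxyphenol | Oc1cc(OCc9ccccc9)cc(OCc9ccccc9)c1 | starting material
13 | (2R,3S)-2-{(R)-[3,4-bis(benzyloxy)phenyl][3,5-bis(benzyloxy)phenoxy]methyl}-3-(8-bromo-penta-O-benzylepicatechin-6-yl)oxirane (threo ether; key-step precursor) | c9ccccc9COc1cc(OCc9ccccc9)cc(c1)O[C@H](c1ccc(OCc9ccccc9)c(OCc9ccccc9)c1)[C@@H]2O[C@H]2c1c(OCc9ccccc9)c(Br)c3c(c1OCc9ccccc9)C[C@@H](OCc9ccccc9)[C@@H](c1ccc(OCc9ccccc9)c(OCc9ccccc9)c1)O3 | intermediate
14 | 5,7,3',4'-tetra-O-benzylepicatechin-(4β→6)-8-bromo-3,5,7,3',4'-penta-O-benzylepicatechin (unit 3 3-OH free; key-step product) | c9ccccc9COc1cc(OCc9ccccc9)c2c(c1)O[C@H](c1ccc(OCc9ccccc9)c(OCc9ccccc9)c1)[C@H](O)[C@H]2c1c(OCc9ccccc9)c(Br)c3c(c1OCc9ccccc9)C[C@@H](OCc9ccccc9)[C@@H](c1ccc(OCc9ccccc9)c(OCc9ccccc9)c1)O3 | intermediate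
15 | 3,5,7,3',4'-penta-O-benzylepicatechin-(4β→6)-8-bromo-3,5,7,3',4'-penta-O-benzylepicatechin | c9ccccc9COc1cc(OCc9ccccc9)c2c(c1)O[C@H](c1ccc(OCc9ccccc9)c(OCc9ccccc9)c1)[C@H](OCc9ccccc9)[C@H]2c1c(OCc9ccccc9)c(Br)c3c(c1OCc9ccccc9)C[C@@H](OCc9ccccc9)[C@@H](c1ccc(OCc9ccccc9)c(OCc9ccccc9)c1)O3 | intermediate
16 | (+)-catechin | Oc1cc(O)c2c(c1)O[C@H](c1ccc(O)c(O)c1)[C@@H](O)C2 | starting material
17 | 5,7,3',4'-tetra-O-benzyl-(+)-catechin | c9ccccc9COc1cc(OCc9ccccc9)c2c(c1)O[C@H](c1ccc(OCc9ccccc9)c(OCc9ccccc9)c1)[C@@H](O)C2 | intermediate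
18 | (2R,3S,4S)-5,7,3',4'-tetra-O-benzyl-4-(2-ethoxyethoxy)flavan-3-ol | c9ccccc9COc1cc(OCc9ccccc9)c2c(c1)O[C@H](c1ccc(OCc9ccccc9)c(OCc9ccccc9)c1)[C@@H](O)[C@H]2OCCOCC | intermediate
19 | (2R,3S,4S)-6,8-dibromo-5,7,3',4'-tetra-O-benzyl-4-(2-ethoxyethoxy)flavan-3-ol | c9ccccc9COc1c(Br)c(OCc9ccccc9)c2c(c1Br)O[C@H](c1ccc(OCc9ccccc9)c(OCc9ccccc9)c1)[C@@H](O)[C@H]2OCCOCC | intermediate
20 | (−)-catechin | Oc1cc(O)c2c(c1)O[C@@H](c1ccc(O)c(O)c1)[C@H](O)C2 | starting material
21 | 5,7,3',4'-tetra-O-benzyl-(−)-catechin | c9ccccc9COc1cc(OCc9ccccc9)c2c(c1)O[C@@H](c1ccc(OCc9ccccc9)c(OCc9ccccc9)c1)[C@H](O)C2 | intermediate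
22 | 8-bromo-5,7,3',4'-tetra-O-benzyl-(−)-catechin | c9ccccc9COc1cc(OCc9ccccc9)c2c(c1Br)O[C@@H](c1ccc(OCc9ccccc9)c(OCc9ccccc9)c1)[C@H](O)C2 | intermediate
23 | 6,8-dibromo-tetra-O-benzyl-(+)-catechin-(4α→6)-8-bromo-tetra-O-benzyl-(−)-catechin (unit 1 3,4-trans; both 3-OH free) | c9ccccc9COc1c(Br)c(OCc9ccccc9)c2c(c1Br)O[C@H](c1ccc(OCc9ccccc9)c(OCc9ccccc9)c1)[C@@H](O)[C@@H]2c1c(OCc9ccccc9)c(Br)c2c(c1OCc9ccccc9)C[C@@H](O)[C@H](c1ccc(OCc9ccccc9)c(OCc9ccccc9)c1)O2 | intermediate
24 | 6,8-dibromo-tetra-O-benzyl-(+)-catechin-(4α→6)-8-bromo-tetra-O-benzyl-4-(2-ethoxyethoxy)-(−)-catechin (ether at C4 of unit 2; 3,4-cis) | c9ccccc9COc1c(Br)c(OCc9ccccc9)c2c(c1Br)O[C@H](c1ccc(OCc9ccccc9)c(OCc9ccccc9)c1)[C@@H](O)[C@@H]2c1c(OCc9ccccc9)c(Br)c2c(c1OCc9ccccc9)[C@@H](OCCOCC)[C@@H](O)[C@H](c1ccc(OCc9ccccc9)c(OCc9ccccc9)c1)O2 | intermediate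
25 | benzylated tetramer, units 1 and 2 catechin-type (2,3-trans-3,4-trans, 3-OH free), units 3 and 4 3-O-benzyl; Br at unit 1 C6/C8, unit 2 C8, unit 4 C8 | c9ccccc9COc1c(Br)c(OCc9ccccc9)c2c(c1Br)O[C@H](c1ccc(OCc9ccccc9)c(OCc9ccccc9)c1)[C@@H](O)[C@@H]2c1c(OCc9ccccc9)c(Br)c2c(c1OCc9ccccc9)[C@H](c1c(OCc9ccccc9)cc(OCc9ccccc9)c3c1O[C@H](c1ccc(OCc9ccccc9)c(OCc9ccccc9)c1)[C@H](OCc9ccccc9)[C@H]3c1c(OCc9ccccc9)c(Br)c3c(c1OCc9ccccc9)C[C@@H](OCc9ccccc9)[C@@H](c1ccc(OCc9ccccc9)c(OCc9ccccc9)c1)O3)[C@@H](O)[C@H](c1ccc(OCc9ccccc9)c(OCc9ccccc9)c1)O2 | intermediate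
26 | tetramer 25 with C3 ketones in units 1 and 2 | c9ccccc9COc1c(Br)c(OCc9ccccc9)c2c(c1Br)O[C@H](c1ccc(OCc9ccccc9)c(OCc9ccccc9)c1)C(=O)[C@@H]2c1c(OCc9ccccc9)c(Br)c2c(c1OCc9ccccc9)[C@H](c1c(OCc9ccccc9)cc(OCc9ccccc9)c3c1O[C@H](c1ccc(OCc9ccccc9)c(OCc9ccccc9)c1)[C@H](OCc9ccccc9)[C@H]3c1c(OCc9ccccc9)c(Br)c3c(c1OCc9ccccc9)C[C@@H](OCc9ccccc9)[C@@H](c1ccc(OCc9ccccc9)c(OCc9ccccc9)c1)O3)C(=O)[C@H](c1ccc(OCc9ccccc9)c(OCc9ccccc9)c1)O2 | intermediate
27 | benzylated, tetrabrominated target (units 1 and 2 2,3-cis-3,4-cis, 3-OH free) | c9ccccc9COc1c(Br)c(OCc9ccccc9)c2c(c1Br)O[C@H](c1ccc(OCc9ccccc9)c(OCc9ccccc9)c1)[C@H](O)[C@@H]2c1c(OCc9ccccc9)c(Br)c2c(c1OCc9ccccc9)[C@H](c1c(OCc9ccccc9)cc(OCc9ccccc9)c3c1O[C@H](c1ccc(OCc9ccccc9)c(OCc9ccccc9)c1)[C@H](OCc9ccccc9)[C@H]3c1c(OCc9ccccc9)c(Br)c3c(c1OCc9ccccc9)C[C@@H](OCc9ccccc9)[C@@H](c1ccc(OCc9ccccc9)c(OCc9ccccc9)c1)O3)[C@H](O)[C@H](c1ccc(OCc9ccccc9)c(OCc9ccccc9)c1)O2 | intermediate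
28 | CNP0120618.3 | Oc1cc(O)c2c(c1)O[C@H](c1ccc(O)c(O)c1)[C@H](O)[C@@H]2c1c(O)cc2c(c1O)[C@H](c1c(O)cc(O)c3c1O[C@H](c1ccc(O)c(O)c1)[C@H](O)[C@H]3c1c(O)cc3c(c1O)C[C@@H](O)[C@@H](c1ccc(O)c(O)c1)O3)[C@H](O)[C@H](c1ccc(O)c(O)c1)O2 | target

**Step count.** Total: 22 steps. Longest linear sequence: 15 steps (steps 1–11, then 19–22).

**Steps most likely to fail**

Step 10. The electron-rich oxirane may ionise completely before the arene arrives, which would erode the inversion at C4 or divert material into hydride shift or closure onto ring B. The fallback makes the same bond by intermolecular coupling and sets out from 2 and 4. Oxidation of 2 with DDQ and 2-ethoxyethanol in CH2Cl2 gives (2R,3R,4S)-5,7,3',4'-tetra-O-benzyl-4-(2-ethoxyethoxy)flavan-3-ol F1. Its Me3SiOTf-promoted Friedel–Crafts coupling with a threefold excess of 4 at −78 °C should give the 4β→6 bond, since epicatechin-type cations are attacked only anti to the 3-OH and C8 of 4 is brominated. The fallback returns to the route at 14 and replaces steps 4–10.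

Step 7. The peptide catalyst may give poor facial selectivity or low conversion with an enone whose β-carbon carries a hindered, electron-rich aryl group. The fallback sets out from 9. Corey–Bakshi–Shibata reduction (B-methyl oxazaborolidine derived from diphenylprolinol, BH3·SMe2, THF, −20 °C) should give (R,E)-1-[3,4-bis(benzyloxy)phenyl]-3-(8-bromo-penta-O-benzylepicatechin-6-yl)prop-2-en-1-ol F2. The catalyst enantiomer is the one that delivers the (R)-carbinol and is to be fixed on a model chalcone. Sharpless epoxidation of F2 (Ti(O-i-Pr)4, L-(+)-diisopropyl tartrate, t-BuOOH, 4 Å MS, CH2Cl2, −20 °C, amine-buffered work-up) then delivers oxygen in the matched, erythro-selective sense and leaves any (S)-carbinol behind by kinetic resolution. It returns to the route at 11 and replaces steps 7 and 8.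

Step 18. Hydride abstraction may be slow on the brominated dimer or may occur at the doubly benzylic C4–H of unit 1 instead of the unit 2 methylene.

**Further compounds**

F1 | step 10 | (2R,3R,4S)-5,7,3',4'-tetra-O-benzyl-4-(2-ethoxyethoxy)flavan-3-ol | c9ccccc9COc1cc(OCc9ccccc9)c2c(c1)O[C@H](c1ccc(OCc9ccccc9)c(OCc9ccccc9)c1)[C@H](O)[C@H]2OCCOCC
F2 | step 7 | (R,E)-1-[3,4-bis(benzyloxy)phenyl]-3-(8-bromo-penta-O-benzylepicatechin-6-yl)prop-2-en-1-ol | O[C@@H](c1ccc(OCc9ccccc9)c(OCc9ccccc9)c1)/C=C/c1c(OCc9ccccc9)c(Br)c3c(c1OCc9ccccc9)C[C@@H](OCc9ccccc9)[C@@H](c1ccc(OCc9ccccc9)c(OCc9ccccc9)c1)O3
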